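**Assumption (one line):** tert-butyl (2-methylbut-3-en-2-yl) carbonate is taken as a catalogue compound; reagents that leave no atoms in the target (e.g. TBSCl) are named under conditions and not numbered.

## Retrosynthetic overview

1. Target 9 ⇐ global desilylation of the bis-TBS ether 8.
2. The two aryl–prenyl bonds (C3, C5) ⇐ one-pot Pd O-tert-prenylation / aromatic Claisen relay run twice from the 4-OH of ketone 6 (proposed new step).
3. The aryl–C(=O) bond ⇐ photo-Fries rearrangement of resorcinol monoester 5 (light-driven key C–C bond formation).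
4. Ester 5 ⇐ resorcinol 4 + bis-TBS acid 3 ⇐ (S)-4-hydroxyphenyllactic acid 2 ⇐ L-tyrosine 1, which supplies the only stereocentre with retention.
5. No ring is formed; both benzene rings are purchased (resorcinol, L-tyrosine).

The target's stereocentre is (S) (O > C(=O)Ar > CH2Ar > H), the same spatial arrangement as L-tyrosine with OH in place of NH2.

## Route

**Step 1**
Reactants: 1, L-tyrosine
Product: 2, (S)-2-hydroxy-3-(4-hydroxyphenyl)propanoic acid
Conditions: NaNO2 (2 equiv, slow aq. addition), 1 M H2SO4, 0 °C → rt, 16 h
Reagents that add atoms: water, O (source of the new OH oxygen)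
Why: Diazotisation of the α-amino acid; the carboxylate displaces N2 to give an α-lactone (inversion) which water opens (second inversion), so the (S) centre of L-tyrosine is carried over with net retention.

**Step 2**
Reactants: 2
Product: 3, (S)-2-[(tert-butyldimethylsilyl)oxy]-3-{4-[(tert-butyldimethylsilyl)oxy]phenyl}propanoic acid
Conditions: TBSCl (3.3 equiv), imidazole, DMF, rt; then AcOH/THF/H2O (3:1:1), rt, 2 h
Reagents that add atoms: TBSCl, CC(C)(C)[Si](C)(C)Cl
Why: Exhaustive silylation followed by selective hydrolysis of the very labile silyl ester leaves the aryl and secondary TBS ethers and frees the acid; the stereocentre is not touched.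

**Step 3**
Reactants: 3; 4, resorcinol (4 equiv)
Product: 5, 3-hydroxyphenyl (S)-2-[(tert-butyldimethylsilyl)oxy]-3-{4-[(tert-butyldimethylsilyl)oxy]phenyl}propanoate
Conditions: EDC·HCl, DMAP (0.1 equiv), CH2Cl2/THF, 0 °C → rt
Reagents that add atoms: none beyond reactant 4 (resorcinol, Oc1cccc(O)c1)
Why: Steglich esterification; excess of the cheap symmetric diphenol gives the monoester, and an α-silyloxy acid has no azlactone pathway, so the centre does not racemise on activation.

**Step 4 (key photochemical C–C bond formation)**
Reactants: 5
Product: 6, (S)-2-[(tert-butyldimethylsilyl)oxy]-3-{4-[(tert-butyldimethylsilyl)oxy]phenyl}-1-(2,4-dihydroxyphenyl)propan-1-one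
Conditions: hν (254 nm, low-pressure Hg), degassed MeCN (0.01 M), FEP flow coil, 15 °C, to ~85% conversion (recycle 5)
Reagents that add atoms: none
Why: Photo-Fries rearrangement: singlet ArO–C(=O) homolysis gives a caged acyl/3-hydroxyphenoxyl pair whose recombination at C6 (ortho) or C4 (para) tautomerises to the same 2,4-dihydroxyaryl ketone (C2 attack is the minor, separable 2,6-isomer); the stereocentre is α to the acyl radical, not the radical carbon, in-cage recombination outruns decarbonylation, and the o-hydroxyketone product is protected from further photochemistry by excited-state proton transfer, so (S) is retained.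

**Step 5 (proposed new step)**
Reactants: 6; 7, tert-butyl (2-methylbut-3-en-2-yl) carbonate (2 × 1.4 equiv)
Product: 8, (S)-2-[(tert-butyldimethylsilyl)oxy]-3-{4-[(tert-butyldimethylsilyl)oxy]phenyl}-1-[2,4-dihydroxy-3,5-bis(3-methylbut-2-en-1-yl)phenyl]propan-1-one
Conditions: Pd(PPh3)4 (5 mol%), 7 (1.4 equiv), PhMe, rt 2 h then 100 °C; cool, second charge of 7 (1.4 equiv) and Pd(PPh3)4 (2 mol%), rt then 100 °C, one pot
Reagents that add atoms: 7, C=CC(C)(C)OC(=O)OC(C)(C)C (delivers two C5H8 prenyl units; CO2 and t-BuOH are lost)
Why: Proposed new method: an oxygen-relayed double C-prenylation in which Pd(0) ionises 7 (–CO2; t-BuO⁻ deprotonates the acidic 4-OH), the phenoxide attacks the π-prenyl-Pd cation at its tertiary terminus to give the 4-O-(1,1-dimethylallyl) ether, and heating triggers an aromatic Claisen [3,3] shift to C3 or C5 with allyl inversion (giving a normal prenyl) and re-aromatisation, which regenerates the 4-OH for a second identical cycle that can only deliver to the remaining ortho carbon; because the acyl-phenoxide is a good leaving group, unproductive ethers (linear O-prenyl, ethers beside an occupied ortho site, O2 ethers) are re-ionised by Pd(0) and funnelled to the irreversible Claisen exit, making the sequence regioconvergent and self-limiting at two prenyls under neutral conditions that should leave the α-silyloxy ketone centre intact; the closest known reaction type is the stepwise Pd-catalysed O-tert-prenylation of a phenol followed by a separate thermal aromatic Claisen rearrangement, which as far as I know has not been run as a twofold one-pot relay from one phenolic oxygen of a 2,4-dihydroxyaryl ketone.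

**Step 6**
Reactants: 8
Product: 9, lespeflorin C6, (S)-1-[2,4-dihydroxy-3,5-bis(3-methylbut-2-en-1-yl)phenyl]-2-hydroxy-3-(4-hydroxyphenyl)propan-1-one
Conditions: TBAF (2.5 equiv), AcOH (3 equiv), THF, 0 °C → rt
Reagents that add atoms: none
Why: Fluoride-mediated cleavage of both silyl ethers; the acetic acid buffer prevents phenoxide/enolate formation (no α-ketol epimerisation) and the medium is too weakly acidic to cyclise the o-prenylphenols to chromans.

## Compound list

1 | L-tyrosine | N[C@@H](Cc1ccc(O)cc1)C(=O)O | starting material
2 | (S)-2-hydroxy-3-(4-hydroxyphenyl)propanoic acid | O=C(O)[C@@H](O)Cc1ccc(O)cc1 | intermediate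
3 | (S)-2-(TBSO)-3-[4-(TBSO)phenyl]propanoic acid | O=C(O)[C@@H](O[Si](C)(C)C(C)(C)C)Cc1ccc(O[Si](C)(C)C(C)(C)C)cc1 | intermediate
4 | resorcinol | Oc1cccc(O)c1 | starting material
5 | 3-hydroxyphenyl (S)-2-(TBSO)-3-[4-(TBSO)phenyl]propanoate | O=C(Oc1cccc(O)c1)[C@@H](O[Si](C)(C)C(C)(C)C)Cc1ccc(O[Si](C)(C)C(C)(C)C)cc1 | intermediate
6 | (S)-2-(TBSO)-3-[4-(TBSO)phenyl]-1-(2,4-dihydroxyphenyl)propan-1-one | O=C(c1ccc(O)cc1O)[C@@H](O[Si](C)(C)C(C)(C)C)Cc1ccc(O[Si](C)(C)C(C)(C)C)cc1 | intermediate
7 | tert-butyl (2-methylbut-3-en-2-yl) carbonate | C=CC(C)(C)OC(=O)OC(C)(C)C | starting material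
8 | (S)-2-(TBSO)-3-[4-(TBSO)phenyl]-1-[2,4-dihydroxy-3,5-diprenylphenyl]propan-1-one | CC(C)=CCc1cc(C(=O)[C@@H](O[Si](C)(C)C(C)(C)C)Cc2ccc(O[Si](C)(C)C(C)(C)C)cc2)c(O)c(CC=C(C)C)c1O | intermediate
9 | lespeflorin C6 | CC(C)=CCc1cc(C(=O)[C@@H](O)Cc2ccc(O)cc2)c(O)c(CC=C(C)C)c1O | target

## Summary

Total steps: 6. Longest linear sequence: 6 (L-tyrosine → 9).

Three steps most likely to fail:

1. **Step 5 (proposed new relay diprenylation).** Risks: stalling after one prenyl, reverse-prenyl by-products, slow Claisen because Pd equilibrates the ether to the linear isomer, or partial epimerisation at 100 °C (check by chiral HPLC). Fallback (known chemistry, +1 step): iodinate 6 at the only activated positions C3/C5 (BnMe3N·ICl2, NaHCO3, CH2Cl2/MeOH), then a twofold Stille coupling of the 3,5-diiodide with tributyl(3-methylbut-2-enyl)stannane (Pd(PPh3)4, DMF, 90 °C; neutral, stereocentre-safe) to give 8.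

2. **Step 4 (photo-Fries).** Risks: inner-filter stalling by the product, the 2,6-dihydroxy regioisomer, and cage escape/decarbonylation giving resorcinol. Fallback: drop the O→C acyl migration and make the ketone by a polar route — convert 3 to its Weinreb amide, add 2,4-bis(benzyloxy)phenyllithium (from 1-bromo-2,4-bis(benzyloxy)benzene, n-BuLi, –78 °C), then hydrogenolyse the benzyl ethers (H2, Pd/C) to reach 6 before any prenyl group is present (+2 steps).

3. **Step 6 (global desilylation).** Risks: slow cleavage of the hindered α-OTBS, α-ketol epimerisation, or chroman formation. Fallback: change the protecting-group plan from step 2 onward to triethylsilyl ethers on both oxygens (TESCl in place of TBSCl) and finish with mild acid solvolysis (PPTS, MeOH, rt) instead of fluoride.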